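**Plan**
- The retrosynthesis cuts the O3–S bond first, then the two O–CH2Ph masks on O3' and O5, then the O3–C1'' glycosidic bond. The O7–CH3 and O4'–CH3 bonds are cut last, which leads back to rutin.
- No ring is built. Rings A, B and C and every C–C bond come with rutin. The forward order is: methylate O7 and O4', benzylate O3' and O5, deglycosylate O3, sulfate O3, debenzylate.
- The five oxygens of the flavonol core differ, and this makes the key step possible. O7–H (ring A, para to C4a) and O4'–H (ring B, para to C1' on the enone carbon C2) are both conjugated with C4=O of ring C. O5–H is chelated to C4=O, O3'–H is unconjugated, and O3 already carries the rutinoside.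
- The target has no stereocentre. The ten sugar stereocentres of rutin are bought, stay untouched and leave in step 3.

Key step: step 1

Assumption: the target is achiral and is drawn as the free hydrogen sulfate. The sulfate is therefore carried as its triethylammonium salt and protonated only in the last operation, cold, because the acid form is prone to solvolysis.

**Step 1**
Reactants: 1 rutin (quercetin 3-O-[α-L-rhamnopyranosyl-(1→6)-β-D-glucopyranoside], dried); 2 iodomethane
Product: 3 7,4'-di-O-methylrutin (ombuoside; O7 and O4' methylated; 5-OH, 3'-OH and six sugar OH free)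
Conditions: K2CO3 (2.0 equiv), MeI (2.1 equiv, slow addition), dry DMF, 0 °C → rt, Ar, dark
Reagents that add atoms: iodomethane, CI
Why: Carbonate ionises O7–H of ring A and O4'–H of ring B, the two phenols whose anions delocalise into C4=O of ring C (O7 para to C4a, O4' para to C1' and on through C2=C3), and each phenoxide displaces iodide from MeI by SN2 to form O7–CH3 and O4'–CH3. The closest known reaction type is the Williamson-type partial O-alkylation of flavonol glycosides in the order of phenol acidity, paralleled by the para-selective mono-alkylation of 3,4-dihydroxyaryl carbonyl compounds under carbonate bases. No ring closes and no stereocentre forms; the ten sugar stereocentres are spectators. The step needs O7/O4' selectivity over O3', O5, O3 and the six sugar hydroxyls: O3'–H is meta to C1' and not conjugated with C4=O, O5–H sits in a six-membered chelate with C4=O, O3 is blocked by the rutinoside, and aliphatic hydroxyls are not ionised by carbonate. Holding base and MeI at two equivalents and adding MeI slowly in the cold should leave the guaiacol-type O3'–H of the product with only hydrogencarbonate as base and no spare electrophile.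

**Step 2**
Reactants: 3 7,4'-di-O-methylrutin; 4 benzyl bromide
Product: 5 3',5-di-O-benzyl-7,4'-di-O-methylrutin (benzyl ethers on O3' and O5, rutinoside unchanged)
Conditions: BnBr (3 equiv), K2CO3 (3 equiv), cat. Bu4NI, DMF, 60 °C, Ar
Reagents that add atoms: benzyl bromide, BrCc1ccccc1
Why: In this Williamson ether synthesis, O3'–H reacts readily, excess reagent and heat in DMF break the O5–H···O=C4 chelate, and the sugar hydroxyls stay un-ionised under carbonate.

**Step 3**
Reactants: 5 3',5-di-O-benzyl-7,4'-di-O-methylrutin
Product: 6 3',5-di-O-benzylombuin (5-benzyloxy-2-(3-benzyloxy-4-methoxyphenyl)-3-hydroxy-7-methoxychromen-4-one)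
Conditions: 2 M HCl, EtOH–H2O, 75 °C; cool, filter
Reagents that add atoms: none
Why: Acid-catalysed glycoside hydrolysis through the glycosyl oxocarbenium ions cleaves only the two acetal linkages, so the aryl methyl and benzyl ethers should persist and O3–H emerges as the only free hydroxyl of an aglycone that crystallises from the medium.

**Step 4**
Reactants: 6 3',5-di-O-benzylombuin; 7 sulfur trioxide–triethylamine complex
Product: 8 triethylammonium 3',5-di-O-benzylombuin 3-sulfate
Conditions: SO3·NEt3 (4 equiv), Et3N (2 equiv), dry DMF, 50 °C; SiO2, CH2Cl2–MeOH–Et3N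
Reagents that add atoms: sulfur trioxide–triethylamine complex, CC[N+](CC)(CC)S(=O)(=O)[O-]
Why: In this O-sulfation with a sulfur trioxide–amine complex, the enolic O3–H is the only hydroxyl left, it takes SO3 from the amine, and the released amine holds the monoester as a stable, chromatographable salt.

**Step 5**
Reactants: 8 triethylammonium 3',5-di-O-benzylombuin 3-sulfate
Product: 10 ombuin 3-O-sulfate (free acid), via triethylammonium ombuin 3-sulfate 9 (not isolated)
Conditions: H2 (1 atm), 10% Pd/C, MeOH–THF, rt; filter; Dowex 50WX8 (H+), MeOH–H2O, 0 °C; freeze-dry at once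
Reagents that add atoms: none
Why: Catalytic hydrogenolysis of aryl benzyl ethers leaves sulfate monoester salts, aryl methyl ethers and the chromone C2=C3 bond intact at one atmosphere, and cation exchange on a sulfonic acid resin then replaces Et3NH+ by H+.

**Compound list**
1 | rutin | C[C@H]1[C@@H]([C@H]([C@H]([C@@H](O1)OC[C@@H]2[C@H]([C@@H]([C@H]([C@@H](O2)OC3=C(OC4=CC(=CC(=C4C3=O)O)O)C5=CC(=C(C=C5)O)O)O)O)O)O)O)O | starting material
2 | iodomethane | CI | starting material
3 | 7,4'-di-O-methylrutin | C[C@H]1[C@@H]([C@H]([C@H]([C@@H](O1)OC[C@@H]2[C@H]([C@@H]([C@H]([C@@H](O2)OC3=C(OC4=CC(=CC(=C4C3=O)O)OC)C5=CC(=C(C=C5)OC)O)O)O)O)O)O)O | intermediate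
4 | benzyl bromide | BrCc1ccccc1 | starting material
5 | 3',5-di-O-benzyl-7,4'-di-O-methylrutin | C[C@H]1[C@@H]([C@H]([C@H]([C@@H](O1)OC[C@@H]2[C@H]([C@@H]([C@H]([C@@H](O2)OC3=C(OC4=CC(=CC(=C4C3=O)OCc6ccccc6)OC)C5=CC(=C(C=C5)OC)OCc7ccccc7)O)O)O)O)O)O | intermediate
6 | 3',5-di-O-benzylombuin | COc1cc(OCc2ccccc2)c2c(=O)c(O)c(-c3ccc(OC)c(OCc4ccccc4)c3)oc2c1 | intermediate
7 | sulfur trioxide–triethylamine complex | CC[N+](CC)(CC)S(=O)(=O)[O-] | starting material
8 | triethylammonium 3',5-di-O-benzylombuin 3-sulfate | COc1cc(OCc2ccccc2)c2c(=O)c(OS(=O)(=O)[O-])c(-c3ccc(OC)c(OCc4ccccc4)c3)oc2c1.CC[NH+](CC)CC | intermediate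
9 | triethylammonium ombuin 3-sulfate | COc1cc(O)c2c(=O)c(OS(=O)(=O)[O-])c(-c3ccc(OC)c(O)c3)oc2c1.CC[NH+](CC)CC | intermediate
10 | ombuin 3-O-sulfate | COc1cc(O)c2c(=O)c(OS(=O)(=O)O)c(-c3ccc(OC)c(O)c3)oc2c1 | target

Total step count: 5. Longest linear sequence: 5 (1 → 3 → 5 → 6 → 8 → 10).

**Steps most likely to fail**

Risk 1 (step 1): site selectivity may erode. Once O4' is capped, O3' can start to compete, and because MeI is limited, material then stays unmethylated at O4'. The fallback replaces free phenoxides by masked ones that are released in order of leaving-group quality.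
- It sets out from 1, which is peracetylated (Ac2O, pyridine) to rutin decaacetate F1.
- Treatment with 2 and anhydrous K2CO3 in refluxing dry acetone is an acetate-displacement alkylation of a polyphenol acetate. It should strip and trap only the two aryl esters whose phenoxides are best stabilised by C4=O, while O3' and O5 remain esterified. This gives 7,4'-di-O-methylrutin octaacetate F2.
- Zemplén deacetylation (cat. NaOMe, MeOH) comes back to the route at 3.

Risk 2 (step 3): the peri 5-O-benzyl ether may be lost, because protonated C4=O assists its acid cleavage, and the hydrolysis then runs unevenly. A sluggish 5-O-benzylation in step 2 would be answered the same way. The fallback gives up the O5 mask and relies on the inertness of the chelated O5–H.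
- It sets out from 3, where only O3' is benzylated (4, about one equivalent, K2CO3, DMF, rt) to give 3'-O-benzyl-7,4'-di-O-methylrutin F3.
- The same acid hydrolysis gives 3'-O-benzylombuin F4.
- A small excess of 7 at rt should sulfate the enolic O3–H and leave O5–H alone, giving triethylammonium 3'-O-benzylombuin 3-sulfate F5.
- Hydrogenolysis (H2, Pd/C) comes back to the route at 9.

Risk 3 (step 5): debenzylation at the hindered O5 may stall, or C2=C3 may be saturated, while the sulfate is already in place. Prolonged exposure would then favour solvolysis of the ester. The fallback uses no benzyl groups and lets the reagent control the site of sulfation.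
- It sets out from 3, which is hydrolysed directly (HCl, EtOH–H2O) to ombuin F6.
- Carbodiimide-mediated sulfation (Bu4N·HSO4, DCC, pyridine, 4 °C) reaches only O7, O4' and O3 in flavonols. With O7 and O4' methylated it should give tetrabutylammonium ombuin 3-sulfate F7.
- Cold cation exchange on the H+ resin comes back to the route at 10.

**Further compounds**
F1 | step 1 | rutin decaacetate | C[C@H]1[C@@H]([C@H]([C@H]([C@@H](O1)OC[C@@H]2[C@H]([C@@H]([C@H]([C@@H](O2)OC3=C(OC4=CC(=CC(=C4C3=O)OC(C)=O)OC(C)=O)C5=CC(=C(C=C5)OC(C)=O)OC(C)=O)OC(C)=O)OC(C)=O)OC(C)=O)OC(C)=O)OC(C)=O)OC(C)=O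
F2 | step 1 | 7,4'-di-O-methylrutin octaacetate | C[C@H]1[C@@H]([C@H]([C@H]([C@@H](O1)OC[C@@H]2[C@H]([C@@H]([C@H]([C@@H](O2)OC3=C(OC4=CC(=CC(=C4C3=O)OC(C)=O)OC)C5=CC(=C(C=C5)OC)OC(C)=O)OC(C)=O)OC(C)=O)OC(C)=O)OC(C)=O)OC(C)=O)OC(C)=O
F3 | step 3 | 3'-O-benzyl-7,4'-di-O-methylrutin | C[C@H]1[C@@H]([C@H]([C@H]([C@@H](O1)OC[C@@H]2[C@H]([C@@H]([C@H]([C@@H](O2)OC3=C(OC4=CC(=CC(=C4C3=O)O)OC)C5=CC(=C(C=C5)OC)OCc6ccccc6)O)O)O)O)O)O
F4 | step 3 | 3'-O-benzylombuin | COc1cc(O)c2c(=O)c(O)c(-c3ccc(OC)c(OCc4ccccc4)c3)oc2c1
F5 | step 3 | triethylammonium 3'-O-benzylombuin 3-sulfate | COc1cc(O)c2c(=O)c(OS(=O)(=O)[O-])c(-c3ccc(OC)c(OCc4ccccc4)c3)oc2c1.CC[NH+](CC)CC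
F6 | step 5 | ombuin | COc1cc(O)c2c(=O)c(O)c(-c3ccc(OC)c(O)c3)oc2c1
F7 | step 5 | tetrabutylammonium ombuin 3-sulfate | COc1cc(O)c2c(=O)c(OS(=O)(=O)[O-])c(-c3ccc(OC)c(O)c3)oc2c1.CCCC[N+](CCCC)(CCCC)CCCC
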